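**Plan**

- Retrosynthetic cuts: (a) the interflavan C4(upper)–C8(lower) bond; (b) in the lower unit the C4–C4a bond and the C3–O(gallate) bond, both made in one 1,2-interchange that expands a 2-aryl-3-(galloyloxymethyl)-2,3-dihydrobenzofuran; (c) the C2–C3 bond of that dihydrobenzofuran, by carbenoid C–H insertion; (d) all benzyl-type ethers.
- Enabling feature: in the lower unit, ring A carbon C4a has oxygen on both ortho carbons (C5, C8a) and on the para carbon (C7) and lies β to the C3–O ester, so it can move between C3 and C4 through a phenonium ion.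
- Forward order: threefold-symmetric phloroglucinol triether → aryldiazoacetate → five-membered O-heterocycle → ring expansion to the six-membered ring C with the gallate delivered to C3 → Friedel–Crafts union with the C4 cation of protected (−)-epicatechin → global hydrogenolysis.
- Stereochemistry: lower C2/C3 come from a catalyst-controlled cis-selective C–H insertion, and C3 is relayed by the stereospecific anti 1,2-shift; upper C2/C3 come from (−)-epicatechin; upper C4 is set by attack anti to the 2-aryl group (4β, 3,4-trans).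

Key step: step 8

Abbreviation: TBB = 3,4,5-tris(benzyloxy)benzyl.
Remark: the sense of induction with Rh2(PTTL)4 is not assigned in advance; of the two mirror-image catalysts, the one found to deliver the (2S,3R)-cis enantiomer of 9 is used.

**Route**

Step 1
Reactants: 1 3,4,5-tris(benzyloxy)benzyl alcohol
Product: 2 3,4,5-tris(benzyloxy)benzyl chloride (TBB chloride)
Conditions: SOCl2, cat. DMF, CH2Cl2, 0 °C to rt
Reagents that add atoms: thionyl chloride, O=S(Cl)Cl
Why: Chlorodehydroxylation of a primary benzylic alcohol through its chlorosulfite should proceed cleanly, the benzyl ethers being inert to these conditions.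

Step 2
Reactants: 3 phloroglucinol triacetate; 2 TBB chloride (3 equiv)
Product: 4 1,3,5-tris(TBB-oxy)benzene
Conditions: NaH (6.6 equiv), H2O (3 equiv), DMF, 0 °C to rt, with a further 0.3 equiv of 2 to drive the third alkylation to completion
Reagents that add atoms: TBB chloride (second equivalent of compound 2), ClCc1cc(OCc2ccccc2)c(OCc2ccccc2)c(OCc2ccccc2)c1; TBB chloride (third equivalent of compound 2), ClCc1cc(OCc2ccccc2)c(OCc2ccccc2)c(OCc2ccccc2)c1
Why: Slow in-situ deacetylation releases each phenoxide in low concentration, so threefold Williamson O-alkylation (one molecule of 2 at each of the three oxygens) should outrun C-alkylation of the phloroglucinol nucleus and the threefold symmetry is kept.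

Step 3
Reactants: 4 1,3,5-tris(TBB-oxy)benzene
Product: 6 methyl 2-oxo-2-[2,4,6-tris(TBB-oxy)phenyl]acetate, via aryl glyoxylyl chloride 5 (not isolated)
Conditions: (COCl)2, CH2Cl2, 0 °C to rt; concentrate; then MeOH, pyridine, CH2Cl2, 0 °C
Reagents that add atoms: oxalyl chloride, ClC(=O)C(=O)Cl; methanol, CO
Why: Uncatalysed Friedel–Crafts acylation of the highly nucleophilic 1,3,5-trialkoxybenzene core (three equivalent positions) followed by methanolysis should give the α-keto ester without a Lewis acid that could cleave the benzyl-type ethers.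

Step 4
Reactants: 6 methyl 2-oxo-2-[2,4,6-tris(TBB-oxy)phenyl]acetate
Product: 8 methyl 2-diazo-2-[2,4,6-tris(TBB-oxy)phenyl]acetate, via tosylhydrazone 7 (not isolated)
Conditions: TsNHNH2, cat. TsOH, toluene, 80 °C; then DBU, CH2Cl2, rt
Reagents that add atoms: p-toluenesulfonyl hydrazide, Cc1ccc(cc1)S(=O)(=O)NN
Why: Condensation to the tosylhydrazone and base-induced loss of sulfinate (Bamford–Stevens reaction) is the standard entry to aryldiazoacetates from aryl glyoxylates.

Step 5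
Reactants: 8 methyl 2-diazo-2-[2,4,6-tris(TBB-oxy)phenyl]acetate
Product: 9 methyl (2S,3R)-cis-2-[3,4,5-tris(benzyloxy)phenyl]-4,6-bis(TBB-oxy)-2,3-dihydrobenzofuran-3-carboxylate
Conditions: Rh2(PTTL)4 (dirhodium tetrakis[N-phthaloyl-tert-leucinate], 2 mol %, whichever enantiomer leads to (2S,3R)-9), toluene, −60 to −40 °C
Reagents that add atoms: none
Why: Intramolecular 1,5 C–H insertion of the rhodium carbenoid into the benzylic ether C–H of an ortho TBB-oxy group (the two ortho ethers are homotopic, so there is no site issue) should give the kinetic cis-2-aryl-2,3-dihydrobenzofuran-3-carboxylate, with C2 and C3 set by the chiral carboxylate ligands.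

Step 6
Reactants: 9 cis-dihydrobenzofuran ester
Product: 10 [(2S,3S)-cis-2-[3,4,5-tris(benzyloxy)phenyl]-4,6-bis(TBB-oxy)-2,3-dihydrobenzofuran-3-yl]methanol
Conditions: iBu2AlH (3 equiv), CH2Cl2, −78 to −20 °C; aq. potassium sodium tartrate (KNaC4H4O6) work-up
Reagents that add atoms: none
Why: Hydride reduction of the ester at low temperature without base should give the primary alcohol with no enolisation, so the cis relationship is kept.

Step 7
Reactants: 10 cis-dihydrobenzofuran methanol; 11 3,4,5-tris(benzyloxy)benzoic acid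
Product: 12 [(2S,3S)-cis-2-[3,4,5-tris(benzyloxy)phenyl]-4,6-bis(TBB-oxy)-2,3-dihydrobenzofuran-3-yl]methyl 3,4,5-tris(benzyloxy)benzoate
Conditions: DCC, cat. DMAP, CH2Cl2, rt
Reagents that add atoms: none
Why: Steglich esterification of a primary alcohol under non-ionising conditions should place the gallate on the exocyclic carbon without touching either stereocenter.

Step 8
Reactants: 12 primary gallate ester of the cis-dihydrobenzofuran
Product: 13 (2R,3R)-2,3-cis-2-[3,4,5-tris(benzyloxy)phenyl]-5,7-bis(TBB-oxy)chroman-3-yl 3,4,5-tris(benzyloxy)benzoate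
Conditions: TMSOTf (0.3 equiv), 2,6-di-tert-butyl-4-methylpyridine (0.5 equiv), CH2Cl2 (0.01 M), −40 to 0 °C
Reagents that add atoms: none
Why: Proposed new method: silylation of the ester carbonyl by TMSOTf turns the primary carboxylate into a leaving group (a silyl ester) whose departure is assisted by ipso attack of ring A carbon C3a on the CH2 carbon (Ar1-3 participation, 3-exo-tet), giving a spiro[2.5]octadienyl (phenonium) cation stabilised by the oxygens on both ortho carbons and the para carbon; the silyl gallate then returns to C3 anti to the breaking C3–C3a bond, so that the aryl carbon and the acyloxy group exchange places and the five-membered ring becomes the six-membered ring C. The closest known reaction type is the phenonium-ion Wagner–Meerwein 1,2-aryl shift with ion-pair return in the solvolysis of β-arylalkyl sulfonates, combined with TMSOTf activation of an ester leaving group as in Vorbrüggen-type glycosylation. Ring C is therefore closed by ring expansion (C4–C4a bond made by the 3-exo-tet ipso attack, old C3–C3a bond cut when the three-membered ring opens), not by cyclisation of a chain. The new stereocenter C3 of the chroman is controlled by the stereospecific anti opening (inversion at C3), which relays the cis relationship of 12 into the 2,3-cis (2R,3R) arrangement, while C2 is not touched. The step needs return at C3 and not at CH2, and no ionisation at C2: return at CH2 only regenerates 12 and is reversible, whereas the secondary ester on the unstrained six-membered ring should be the thermodynamic sink (relief of the cis-2,3 strain of the five-membered ring, secondary versus primary C–O) and should re-ionise slowly because its axial C3–O bond is not anti to C4–C4a. Competing 1,2-shift of hydrogen or of ring B from C2 to C3 is disfavoured because the spiro intermediate holds both at about 120° to the breaking C3–C3a bond, so neither is antiperiplanar to it.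

Step 9
Reactants: 14 (−)-epicatechin
Product: 15 5,7,3',4'-tetra-O-benzyl-(−)-epicatechin
Conditions: BnBr (4.4 equiv), K2CO3, DMF, 0 °C to rt
Reagents that add atoms: benzyl bromide, BrCc1ccccc1
Why: Williamson etherification under carbonate conditions should benzylate the four phenols only, leaving the secondary 3-OH and both stereocenters unchanged.

Step 10
Reactants: 15 5,7,3',4'-tetra-O-benzyl-(−)-epicatechin
Product: 16 4β-(2-ethoxyethoxy)-5,7,3',4'-tetra-O-benzyl-(−)-epicatechin (C2 and C3 as in epicatechin, C4 (S), alkoxy trans to 3-OH)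
Conditions: DDQ (2 equiv), 2-ethoxyethanol, CH2Cl2, rt
Reagents that add atoms: 2-ethoxyethanol, CCOCCO
Why: DDQ oxidation of the benzylic C4–H to the ring-A-stabilised cation, trapped by the alcohol on the face anti to the 2-aryl group, should give the 4β-alkoxy (3,4-trans) ether as with other benzylated flavan-3-ols.

Step 11
Reactants: 16 4β-(2-ethoxyethoxy) electrophile; 13 protected epigallocatechin gallate (1.5 equiv, excess recovered)
Product: 17 5,7,3',4'-tetra-O-benzyl-epicatechin-(4β→8)-[5,7-di-O-TBB-3',4',5'-tri-O-benzyl-epigallocatechin 3-O-(3,4,5-tri-O-benzylgallate)]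
Conditions: TMSOTf (0.2 equiv), CH2Cl2, −78 °C, slow addition of 16
Reagents that add atoms: none
Why: Lewis-acid ionisation of the 4-alkoxy group gives the C4 benzylic cation, which should undergo Friedel–Crafts attack by the more accessible and more nucleophilic C8 of 13 on the face anti to the 2-aryl and 3-OH groups, setting the 4β (3,4-trans) interflavan bond as in known procyanidin couplings.

Step 12
Reactants: 17 protected dimer
Product: 18 epicatechin-(4β→8)-epigallocatechin 3-O-gallate (CNP0246304.2)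
Conditions: H2 (1 atm), Pd(OH)2/C, THF/MeOH/H2O, rt
Reagents that add atoms: none
Why: Hydrogenolysis should remove all sixteen benzyl ethers and cleave the two TBB aryl ethers at their benzylic C–O bonds, leaving the gallate ester, the interflavan bond and all stereocenters intact.

**Compound list**

1 | 3,4,5-tris(benzyloxy)benzyl alcohol | OCc1cc(OCc2ccccc2)c(OCc2ccccc2)c(OCc2ccccc2)c1 | starting material
2 | 3,4,5-tris(benzyloxy)benzyl chloride | ClCc1cc(OCc2ccccc2)c(OCc2ccccc2)c(OCc2ccccc2)c1 | intermediate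
3 | phloroglucinol triacetate | CC(=O)Oc1cc(OC(C)=O)cc(OC(C)=O)c1 | starting material
4 | 1,3,5-tris(TBB-oxy)benzene | c1c(OCc2cc(OCc3ccccc3)c(OCc3ccccc3)c(OCc3ccccc3)c2)cc(OCc2cc(OCc3ccccc3)c(OCc3ccccc3)c(OCc3ccccc3)c2)cc1OCc1cc(OCc2ccccc2)c(OCc2ccccc2)c(OCc2ccccc2)c1 | intermediate
5 | 2-oxo-2-[2,4,6-tris(TBB-oxy)phenyl]acetyl chloride | O=C(Cl)C(=O)c1c(OCc2cc(OCc3ccccc3)c(OCc3ccccc3)c(OCc3ccccc3)c2)cc(OCc2cc(OCc3ccccc3)c(OCc3ccccc3)c(OCc3ccccc3)c2)cc1OCc1cc(OCc2ccccc2)c(OCc2ccccc2)c(OCc2ccccc2)c1 | intermediate (not isolated)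
6 | methyl 2-oxo-2-[2,4,6-tris(TBB-oxy)phenyl]acetate | COC(=O)C(=O)c1c(OCc2cc(OCc3ccccc3)c(OCc3ccccc3)c(OCc3ccccc3)c2)cc(OCc2cc(OCc3ccccc3)c(OCc3ccccc3)c(OCc3ccccc3)c2)cc1OCc1cc(OCc2ccccc2)c(OCc2ccccc2)c(OCc2ccccc2)c1 | intermediate
7 | N-tosylhydrazone of 6 | COC(=O)C(=NNS(=O)(=O)c1ccc(C)cc1)c1c(OCc2cc(OCc3ccccc3)c(OCc3ccccc3)c(OCc3ccccc3)c2)cc(OCc2cc(OCc3ccccc3)c(OCc3ccccc3)c(OCc3ccccc3)c2)cc1OCc1cc(OCc2ccccc2)c(OCc2ccccc2)c(OCc2ccccc2)c1 | intermediate (not isolated)
8 | methyl 2-diazo-2-[2,4,6-tris(TBB-oxy)phenyl]acetate | COC(=O)C(=[N+]=[N-])c1c(OCc2cc(OCc3ccccc3)c(OCc3ccccc3)c(OCc3ccccc3)c2)cc(OCc2cc(OCc3ccccc3)c(OCc3ccccc3)c(OCc3ccccc3)c2)cc1OCc1cc(OCc2ccccc2)c(OCc2ccccc2)c(OCc2ccccc2)c1 | intermediate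
9 | methyl (2S,3R)-cis-2-[3,4,5-tris(benzyloxy)phenyl]-4,6-bis(TBB-oxy)-2,3-dihydrobenzofuran-3-carboxylate | COC(=O)[C@@H]1c2c(OCc3cc(OCc4ccccc4)c(OCc4ccccc4)c(OCc4ccccc4)c3)cc(OCc3cc(OCc4ccccc4)c(OCc4ccccc4)c(OCc4ccccc4)c3)cc2O[C@@H]1c1cc(OCc2ccccc2)c(OCc2ccccc2)c(OCc2ccccc2)c1 | intermediate
10 | [(2S,3S)-cis-2-[3,4,5-tris(benzyloxy)phenyl]-4,6-bis(TBB-oxy)-2,3-dihydrobenzofuran-3-yl]methanol | OC[C@@H]1c2c(OCc3cc(OCc4ccccc4)c(OCc4ccccc4)c(OCc4ccccc4)c3)cc(OCc3cc(OCc4ccccc4)c(OCc4ccccc4)c(OCc4ccccc4)c3)cc2O[C@@H]1c1cc(OCc2ccccc2)c(OCc2ccccc2)c(OCc2ccccc2)c1 | intermediate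
11 | 3,4,5-tris(benzyloxy)benzoic acid | OC(=O)c1cc(OCc2ccccc2)c(OCc2ccccc2)c(OCc2ccccc2)c1 | starting material
12 | [(2S,3S)-cis-2-[3,4,5-tris(benzyloxy)phenyl]-4,6-bis(TBB-oxy)-2,3-dihydrobenzofuran-3-yl]methyl 3,4,5-tris(benzyloxy)benzoate | O=C(OC[C@@H]1c2c(OCc3cc(OCc4ccccc4)c(OCc4ccccc4)c(OCc4ccccc4)c3)cc(OCc3cc(OCc4ccccc4)c(OCc4ccccc4)c(OCc4ccccc4)c3)cc2O[C@@H]1c1cc(OCc2ccccc2)c(OCc2ccccc2)c(OCc2ccccc2)c1)c1cc(OCc2ccccc2)c(OCc2ccccc2)c(OCc2ccccc2)c1 | intermediate
13 | (2R,3R)-2,3-cis-2-[3,4,5-tris(benzyloxy)phenyl]-5,7-bis(TBB-oxy)chroman-3-yl 3,4,5-tris(benzyloxy)benzoate | O=C(O[C@@H]1Cc2c(OCc3cc(OCc4ccccc4)c(OCc4ccccc4)c(OCc4ccccc4)c3)cc(OCc3cc(OCc4ccccc4)c(OCc4ccccc4)c(OCc4ccccc4)c3)cc2O[C@@H]1c1cc(OCc2ccccc2)c(OCc2ccccc2)c(OCc2ccccc2)c1)c1cc(OCc2ccccc2)c(OCc2ccccc2)c(OCc2ccccc2)c1 | intermediate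
14 | (−)-epicatechin, (2R,3R) | O[C@@H]1Cc2c(O)cc(O)cc2O[C@@H]1c1ccc(O)c(O)c1 | starting material
15 | 5,7,3',4'-tetra-O-benzyl-(−)-epicatechin | O[C@@H]1Cc2c(OCc3ccccc3)cc(OCc3ccccc3)cc2O[C@@H]1c1ccc(OCc2ccccc2)c(OCc2ccccc2)c1 | intermediate
16 | 4β-(2-ethoxyethoxy)-5,7,3',4'-tetra-O-benzyl-(−)-epicatechin | CCOCCO[C@H]1c2c(OCc3ccccc3)cc(OCc3ccccc3)cc2O[C@H](c2ccc(OCc3ccccc3)c(OCc3ccccc3)c2)[C@@H]1O | intermediate
17 | 5,7,3',4'-tetra-O-benzyl-epicatechin-(4β→8)-[5,7-di-O-TBB-3',4',5'-tri-O-benzyl-epigallocatechin 3-O-(3,4,5-tri-O-benzylgallate)] | O=C(O[C@@H]1Cc2c(OCc3cc(OCc4ccccc4)c(OCc4ccccc4)c(OCc4ccccc4)c3)cc(OCc3cc(OCc4ccccc4)c(OCc4ccccc4)c(OCc4ccccc4)c3)c([C@H]3c4c(OCc5ccccc5)cc(OCc5ccccc5)cc4O[C@H](c4ccc(OCc5ccccc5)c(OCc5ccccc5)c4)[C@@H]3O)c2O[C@@H]1c1cc(OCc2ccccc2)c(OCc2ccccc2)c(OCc2ccccc2)c1)c1cc(OCc2ccccc2)c(OCc2ccccc2)c(OCc2ccccc2)c1 | intermediate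
18 | epicatechin-(4β→8)-epigallocatechin 3-O-gallate | O=C(O[C@@H]1Cc2c(O)cc(O)c([C@H]3c4c(O)cc(O)cc4O[C@H](c4ccc(O)c(O)c4)[C@@H]3O)c2O[C@@H]1c1cc(O)c(O)c(O)c1)c1cc(O)c(O)c(O)c1 | target

**Totals and risks**

Total step count: 12. Longest linear sequence: 10 steps (steps 1 to 8, then 11 and 12).

Steps most likely to fail:

1. Step 8 (proposed new method). The carboxylate may return only to the CH2 carbon without productive turnover, the benzylic C2–O1 ether may ionise with loss of the cis relationship, or the Lewis acid may cleave benzyl-type ethers. The fallback uses a Tiffeneau–Demjanov ring expansion and known steps only; it sets out from 9 and comes back at 13. Deprotonation of 9 with KN(SiMe3)2 and oxidation of the enolate with 2-(phenylsulfonyl)-3-phenyloxaziridine at −78 °C would give the tertiary α-hydroxy ester F1. Amidation with Me3Al/NH4Cl would give the α-hydroxy amide F2, and LiAlH4 reduction the amino alcohol F3. Diazotisation (NaNO2, aqueous AcOH, 0 °C) should trigger migration of the electron-rich ring A carbon and give the (2R)-flavan-3-one F4. Reduction with LiBH(sec-Bu)3 at −78 °C, hydride arriving anti to the 2-aryl group, should give the 2,3-cis alcohol F5, and DCC/DMAP esterification with 11 would return 13.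

2. Step 5. The congested 2,6-dialkoxyaryl carbenoid may insert with poor enantio- or diastereocontrol, may dimerise, or the cis ester may epimerise to trans.

3. Step 11. The cation from 16 may self-condense through its own ring A, may attack C6 instead of C8 of 13, or the Lewis acid may strip TBB ethers. The fallback caps C8 of the electrophile with bromine so that equimolar coupling is possible; it sets out from 15 and comes back at 18. NBS in CH2Cl2 at −78 to −40 °C would give 8-bromo-5,7,3',4'-tetra-O-benzylepicatechin F6, and DDQ/2-ethoxyethanol its 4β-(2-ethoxyethoxy) derivative F7. TMSOTf-mediated coupling with 13 (1 equiv) would give the brominated protected dimer F8. Hydrogenolysis over Pd(OH)2/C with Et3N would remove the bromine together with all benzyl-type ethers to give 18.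

**Further compounds**

F1 | step 8 | methyl 2-[3,4,5-tris(benzyloxy)phenyl]-3-hydroxy-4,6-bis(TBB-oxy)-2,3-dihydrobenzofuran-3-carboxylate (C2 as in 9, OH trans to the 2-aryl group) | COC(=O)[C@]1(O)c2c(OCc3cc(OCc4ccccc4)c(OCc4ccccc4)c(OCc4ccccc4)c3)cc(OCc3cc(OCc4ccccc4)c(OCc4ccccc4)c(OCc4ccccc4)c3)cc2O[C@@H]1c1cc(OCc2ccccc2)c(OCc2ccccc2)c(OCc2ccccc2)c1
F2 | step 8 | 2-[3,4,5-tris(benzyloxy)phenyl]-3-hydroxy-4,6-bis(TBB-oxy)-2,3-dihydrobenzofuran-3-carboxamide (configuration as in F1) | NC(=O)[C@]1(O)c2c(OCc3cc(OCc4ccccc4)c(OCc4ccccc4)c(OCc4ccccc4)c3)cc(OCc3cc(OCc4ccccc4)c(OCc4ccccc4)c(OCc4ccccc4)c3)cc2O[C@@H]1c1cc(OCc2ccccc2)c(OCc2ccccc2)c(OCc2ccccc2)c1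
F3 | step 8 | 3-(aminomethyl)-2-[3,4,5-tris(benzyloxy)phenyl]-4,6-bis(TBB-oxy)-2,3-dihydrobenzofuran-3-ol (configuration as in F1) | NC[C@]1(O)c2c(OCc3cc(OCc4ccccc4)c(OCc4ccccc4)c(OCc4ccccc4)c3)cc(OCc3cc(OCc4ccccc4)c(OCc4ccccc4)c(OCc4ccccc4)c3)cc2O[C@@H]1c1cc(OCc2ccccc2)c(OCc2ccccc2)c(OCc2ccccc2)c1
F4 | step 8 | (2R)-2-[3,4,5-tris(benzyloxy)phenyl]-5,7-bis(TBB-oxy)chroman-3-one | O=C1Cc2c(OCc3cc(OCc4ccccc4)c(OCc4ccccc4)c(OCc4ccccc4)c3)cc(OCc3cc(OCc4ccccc4)c(OCc4ccccc4)c(OCc4ccccc4)c3)cc2O[C@@H]1c1cc(OCc2ccccc2)c(OCc2ccccc2)c(OCc2ccccc2)c1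
F5 | step 8 | (2R,3R)-2,3-cis-2-[3,4,5-tris(benzyloxy)phenyl]-5,7-bis(TBB-oxy)chroman-3-ol | O[C@@H]1Cc2c(OCc3cc(OCc4ccccc4)c(OCc4ccccc4)c(OCc4ccccc4)c3)cc(OCc3cc(OCc4ccccc4)c(OCc4ccccc4)c(OCc4ccccc4)c3)cc2O[C@@H]1c1cc(OCc2ccccc2)c(OCc2ccccc2)c(OCc2ccccc2)c1
F6 | step 11 | 8-bromo-5,7,3',4'-tetra-O-benzyl-(−)-epicatechin | O[C@@H]1Cc2c(OCc3ccccc3)cc(OCc3ccccc3)c(Br)c2O[C@@H]1c1ccc(OCc2ccccc2)c(OCc2ccccc2)c1
F7 | step 11 | 8-bromo-4β-(2-ethoxyethoxy)-5,7,3',4'-tetra-O-benzyl-(−)-epicatechin | CCOCCO[C@H]1c2c(OCc3ccccc3)cc(OCc3ccccc3)c(Br)c2O[C@H](c2ccc(OCc3ccccc3)c(OCc3ccccc3)c2)[C@@H]1O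
F8 | step 11 | 8-bromo derivative (upper unit) of protected dimer 17 | O=C(O[C@@H]1Cc2c(OCc3cc(OCc4ccccc4)c(OCc4ccccc4)c(OCc4ccccc4)c3)cc(OCc3cc(OCc4ccccc4)c(OCc4ccccc4)c(OCc4ccccc4)c3)c([C@H]3c4c(OCc5ccccc5)cc(OCc5ccccc5)c(Br)c4O[C@H](c4ccc(OCc5ccccc5)c(OCc5ccccc5)c4)[C@@H]3O)c2O[C@@H]1c1cc(OCc2ccccc2)c(OCc2ccccc2)c(OCc2ccccc2)c1)c1cc(OCc2ccccc2)c(OCc2ccccc2)c(OCc2ccccc2)c1
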